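**Strategy**

The bicycle is cut at C1–C5 and C6–C7. Because the C1–C5 bond is common to the cyclopentane and the cycloheptene (C1, C5–C10), and C1 and C5 are otherwise linked only through C2, C3 and C4, a C5≡C6 alkyne can be tied by that short chain to a C1=C10 alkenyl siloxycyclopropane (C7, C8, C9). One rhodium-catalysed [5+2] cycloaddition then closes both rings, makes two C–C bonds and the quaternary C1, and leaves a C9 silyl enol ether and a C5=C6 alkene for later oxygenation. The precursor is an acyclic (E)-enyne built on the carbinol carbon of (S)-terpinen-4-ol (C4) and ends in a (1S,2R)-siloxy(methyl)cyclopropane whose configuration is relayed to C1.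

Key step: step 9

**Remarks on the chemistry**

- Numbering: C1 angular-methyl ring-fusion carbon, C2–C3 ring CH2, C4 isopropyl carbinol carbon, C5 second ring-fusion carbon, C6–C10 the other seven-ring atoms (C8 carries the ring methyl). Open-chain intermediates are numbered by the ring atoms they become; β is the face of the C1 methyl group.
- Assumption: (S)-terpinen-4-ol is used as a single enantiomer; its carbinol carbon maps onto C4 of the target with the required configuration and is never touched.
- The cycloaddition is stereospecific with respect to the cyclopropane, so the configuration of C1 follows from C9 and from the alkene geometry, not from C4. The cyclopropane is therefore made as one isomer (step 8) and the (E)-alkene is purified (step 3).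
- Assumption: the L,L-dipeptide in step 8 is taken to give the (1S,2R) cyclopropane; if the sense proves opposite, its D,D antipode is used.
- Borane would reduce a C9 ketone and could not tell two trisubstituted alkenes apart, so the ketone is stored as its enol triflate during hydroboration (steps 11–14).
- A methyl ketone would compete in enol sulfonate formation, so the aldehyde is kept as an acetal until the ketone has been olefinated (steps 2–5). A phosphonoacetamide is used for the olefination because β-ketophosphonates react poorly with ketones.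

**Route**

Step 1
Reactants: 1 (S)-terpinen-4-ol
Product: 2 (S)-triethyl{[4-methyl-1-(propan-2-yl)cyclohex-3-en-1-yl]oxy}silane
Conditions: TESOTf, 2,6-lutidine, CH2Cl2, 0 °C to rt
Reagents that add atoms: triethylsilyl trifluoromethanesulfonate, CC[Si](CC)(CC)OS(=O)(=O)C(F)(F)F
Why: Silyl triflate and a hindered pyridine base silylate the tertiary alcohol (silyl ether protection) without touching the C4 stereocentre or the alkene.

Step 2
Reactants: 2 (S)-triethyl{[4-methyl-1-(propan-2-yl)cyclohex-3-en-1-yl]oxy}silane
Product: 5 (5S)-7,7-dimethoxy-5-(propan-2-yl)-5-(triethylsilyloxy)heptan-2-one, via methoxy hydroperoxide 3 (not isolated), via hydroperoxy acetal 4 (not isolated)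
Conditions: O3, CH2Cl2/MeOH, −78 °C; PPTS (cat.), −78 °C to rt; NaHCO3, Me2S, rt
Reagents that add atoms: ozone, [O-][O+]=O; methanol, CO
Why: Ozonolysis in methanol (Criegee mechanism, unsymmetrical work-up of the Schreiber type) places the carbonyl oxide on the more substituted carbon, where methanol holds it as the methoxy hydroperoxide while mild acid acetalises only the free aldehyde, and Me2S then releases the methyl ketone, so the two ends are differentiated in one flask.

Step 3
Reactants: 5 (5S)-7,7-dimethoxy-5-(propan-2-yl)-5-(triethylsilyloxy)heptan-2-one; 6 diethyl {2-[methoxy(methyl)amino]-2-oxoethyl}phosphonate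
Product: 7 (2E,6S)-N-methoxy-8,8-dimethoxy-N,3-dimethyl-6-(propan-2-yl)-6-(triethylsilyloxy)oct-2-enamide
Conditions: NaH, THF, 0 °C, then 5, reflux; chromatography to remove the (Z)-isomer
Reagents that add atoms: none
Why: Horner–Wadsworth–Emmons olefination of the methyl ketone should favour the (E)-amide, in which the longer chain is trans to the carbonyl group, and the minor (Z)-isomer is removed here because the alkene geometry later decides the configuration of C1.

Step 4
Reactants: 7 (2E,6S)-N-methoxy-8,8-dimethoxy-N,3-dimethyl-6-(propan-2-yl)-6-(triethylsilyloxy)oct-2-enamide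
Product: 9 (2E,6S)-N-methoxy-N,3-dimethyl-8-oxo-6-(propan-2-yl)-6-(triethylsilyloxy)oct-2-enamide, via collidinium salt 8 (not isolated)
Conditions: TESOTf, 2,4,6-collidine, CH2Cl2, 0 °C; then H2O
Reagents that add atoms: water, O
Why: Acetal cleavage under basic conditions (silyl triflate and collidine give a pyridinium N,O-acetal that water hydrolyses) should free the aldehyde without acid, so the tertiary silyl ether and the enamide survive.

Step 5
Reactants: 9 (2E,6S)-N-methoxy-N,3-dimethyl-8-oxo-6-(propan-2-yl)-6-(triethylsilyloxy)oct-2-enamide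
Product: 11 (2E,6R)-6-ethynyl-N-methoxy-N,3,7-trimethyl-6-(triethylsilyloxy)oct-2-enamide, via alkenyl nonaflate 10 (not isolated)
Conditions: nonafluorobutanesulfonyl fluoride, phosphazene base P2-Et, DMF, −30 °C to rt
Reagents that add atoms: none
Why: One-pot conversion of an enolisable aldehyde into a terminal alkyne by O-sulfonylation of the enolate and E2 elimination of the alkenyl nonaflate with the phosphazene base, the aldehyde being the only readily enolised carbonyl group now that the ketone has become an enamide.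

Step 6
Reactants: 11 (2E,6R)-6-ethynyl-N-methoxy-N,3,7-trimethyl-6-(triethylsilyloxy)oct-2-enamide; 12 ethylmagnesium bromide
Product: 14 (4E,8R)-8-ethynyl-5,9-dimethyl-8-(triethylsilyloxy)dec-4-en-3-one, via magnesium hemiaminal 13 (not isolated)
Conditions: EtMgBr (3 equiv), THF, −20 to 0 °C; aq. NH4Cl
Reagents that add atoms: none
Why: Weinreb ketone synthesis, in which the chelated magnesium adduct resists a second addition until work-up, while one equivalent of the Grignard reagent is spent on the alkyne C–H, which is restored on quenching.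

Step 7
Reactants: 14 (4E,8R)-8-ethynyl-5,9-dimethyl-8-(triethylsilyloxy)dec-4-en-3-one
Product: 15 tert-butyl{[(2Z,4E,8R)-8-ethynyl-5,9-dimethyl-8-(triethylsilyloxy)deca-2,4-dien-3-yl]oxy}dimethylsilane
Conditions: TBSOTf, Et3N, CH2Cl2, −78 to 0 °C
Reagents that add atoms: tert-butyldimethylsilyl trifluoromethanesulfonate, CC(C)(C)[Si](C)(C)OS(=O)(=O)C(F)(F)F
Why: Soft enolisation with silyl triflate and amine removes a proton from the ethyl CH2 to give the cross-conjugated 2-silyloxydiene, the (Z)-enol ether (OSi cis to CH3) being favoured by allylic strain, while the alkyne C–H is not acidic enough for triethylamine.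

Step 8
Reactants: 15 tert-butyl{[(2Z,4E,8R)-8-ethynyl-5,9-dimethyl-8-(triethylsilyloxy)deca-2,4-dien-3-yl]oxy}dimethylsilane; 16 diiodomethane
Product: 17 tert-butyl{[(1S,2R)-1-[(1E,5R)-5-ethynyl-2,6-dimethyl-5-(triethylsilyloxy)hept-1-en-1-yl]-2-methylcyclopropyl]oxy}dimethylsilane
Conditions: Et2Zn, CH2I2, Boc-L-Val-L-Pro-OMe (1.25 equiv), CH2Cl2, −40 to 0 °C
Reagents that add atoms: none
Why: Simmons–Smith (Furukawa) cyclopropanation is selective for the electron-rich enol ether double bond over the C1=C10 alkene and stereospecific, so the (Z)-enol ether gives methyl cis to silyloxy, and the zinc carbenoid bound to the chiral dipeptide chooses the alkene face and thereby sets C9 (S) and C8 (R) by reagent control, the remote C4 centre having no influence.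

Step 9
Reactants: 17 tert-butyl{[(1S,2R)-1-[(1E,5R)-5-ethynyl-2,6-dimethyl-5-(triethylsilyloxy)hept-1-en-1-yl]-2-methylcyclopropyl]oxy}dimethylsilane
Product: 18 9-(tert-butyldimethylsilyloxy)-4β-(triethylsilyloxy)dauca-5,9-diene (1β-methyl, 8α-methyl)
Conditions: [Rh(CO)2Cl]2 (5 mol %), ClCH2CH2Cl (0.01 M), 80 °C, argon
Reagents that add atoms: none
Why: Proposed new method: monovalent rhodium binds the C1=C10 alkene and inserts into the unsubstituted C9–C7 cyclopropane bond, helped by the siloxy donor, to give an allyl/alkyl rhodacycle, the tethered alkyne then inserts at C1 and C6–C7 reductive elimination frees the catalyst; the closest known reaction type is the rhodium-catalysed intramolecular [5+2] cycloaddition of (siloxy)vinylcyclopropanes with tethered alkynes, established only for alkene termini that carry one carbon substituent, whereas here C1 also bears a methyl group and becomes quaternary. The five-membered ring closes by 5-exo insertion of the alkyne at the C1 end of the allyl unit across the C2–C3–C4 chain, and the seven-membered ring closes by C(sp2)–C(sp3) reductive elimination of C6 and C7 from the eight-membered rhodacycle. C1 is the only new stereocentre and is set by chirality transfer from the cyclopropane, because rhodium sits on the alkene face on which C7 lies, so the (9S,8R) ring together with the (E)-alkene delivers C5 to the face that puts the methyl group cis to the C4 silyloxy group, C4 itself being a matched bystander. The step needs cleavage of C9–C7 and not of C9–C8, and cycloaddition instead of alkyne oligomerisation; the methyl group on C8, trans to the alkenyl group, makes the substituted bond less accessible to the metal, and the fully substituted C4 folds the chain toward the reacting conformer and shields the alkyne. The siloxy group is kept because it speeds ring opening and ends as the C9 enol ether that step 10 needs.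

Step 10
Reactants: 18 9-(tert-butyldimethylsilyloxy)-4β-(triethylsilyloxy)dauca-5,9-diene
Product: 20 10α-(tert-butyldimethylsilyloxy)-4β-(triethylsilyloxy)dauc-5-en-9-one (8α-methyl), via silyloxy epoxide 19 (not isolated)
Conditions: mCPBA (1.05 equiv), NaHCO3, CH2Cl2, −20 °C to rt
Reagents that add atoms: 3-chloroperoxybenzoic acid, OOC(=O)c1cccc(Cl)c1
Why: Rubottom oxidation, in which the peracid epoxidises the electron-rich silyl enol ether faster than the hindered C5=C6 alkene and from the α face, anti to the pseudoaxial angular methyl on C1, and the silyloxy epoxide opens with 1,4-silyl shift to the 10α-silyloxy ketone.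

Step 11
Reactants: 20 10α-(tert-butyldimethylsilyloxy)-4β-(triethylsilyloxy)dauc-5-en-9-one
Product: 22 10α-(tert-butyldimethylsilyloxy)-4β-(triethylsilyloxy)dauca-5,8-dien-9-yl trifluoromethanesulfonate, via potassium enolate 21 (not isolated)
Conditions: KN(SiMe3)2, THF, −78 °C; then N-(5-chloropyridin-2-yl)bis(trifluoromethanesulfonimide), −78 to −20 °C
Reagents that add atoms: N-(5-chloropyridin-2-yl)bis(trifluoromethanesulfonimide), FC(F)(F)S(=O)(=O)N(c1ccc(Cl)cn1)S(=O)(=O)C(F)(F)F
Why: Kinetic enolate formation at C8 (the C10 hydrogen is shielded by the silyloxy group and the quaternary C1) and O-sulfonylation with the Comins reagent give the tetrasubstituted enol triflate, which fixes the future alkene at C8=C9, masks the ketone against borane and erases the C8 stereocentre on purpose.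

Step 12
Reactants: 22 10α-(tert-butyldimethylsilyloxy)-4β-(triethylsilyloxy)dauca-5,8-dien-9-yl trifluoromethanesulfonate
Product: 24 10α-(tert-butyldimethylsilyloxy)-6α-hydroxy-4β-(triethylsilyloxy)-5α-dauc-8-en-9-yl trifluoromethanesulfonate, via alkylborane 23 (not isolated)
Conditions: BH3·THF, THF, 0 °C to rt; then NaBO3·4H2O, THF/H2O, rt
Reagents that add atoms: sodium perborate (used as the tetrahydrate), [Na+].[Na+].O[B-]1(O)OO[B-](O)(O)OO1
Why: Hydroboration–oxidation adds H and B syn, with boron on the less substituted C6 and from the α face anti to the angular methyl as with steroidal 5-enes, which sets the 5α-hydrogen (trans ring fusion) and, after oxidation with retention, the 6α-oxygen cis to it, the electron-poor tetrasubstituted enol triflate being inert to borane.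

Step 13
Reactants: 24 10α-(tert-butyldimethylsilyloxy)-6α-hydroxy-4β-(triethylsilyloxy)-5α-dauc-8-en-9-yl trifluoromethanesulfonate; 25 4-methoxybenzoyl chloride
Product: 26 10α-(tert-butyldimethylsilyloxy)-9-(trifluoromethanesulfonyloxy)-4β-(triethylsilyloxy)-5α-dauc-8-en-6α-yl 4-methoxybenzoate
Conditions: Et3N, DMAP (cat.), CH2Cl2, 0 °C to rt
Reagents that add atoms: none
Why: DMAP-catalysed acyl transfer (nucleophilic catalysis) esterifies the only free hydroxyl group with retention at C6.

Step 14
Reactants: 26 10α-(tert-butyldimethylsilyloxy)-9-(trifluoromethanesulfonyloxy)-4β-(triethylsilyloxy)-5α-dauc-8-en-6α-yl 4-methoxybenzoate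
Product: 27 10α-(tert-butyldimethylsilyloxy)-4β-(triethylsilyloxy)-5α-dauc-8-en-6α-yl 4-methoxybenzoate
Conditions: Pd(OAc)2 (5 mol %), PPh3, HCO2H, Bu3N, DMF, 60 °C
Reagents that add atoms: none
Why: Palladium-catalysed reduction of the enol triflate (oxidative addition to zerovalent palladium, formate to hydride with loss of CO2, reductive elimination) replaces the triflate by hydrogen and leaves the C8=C9 alkene, the ester and the silyl ethers untouched.

Step 15
Reactants: 27 10α-(tert-butyldimethylsilyloxy)-4β-(triethylsilyloxy)-5α-dauc-8-en-6α-yl 4-methoxybenzoate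
Product: 28 4β,10α-dihydroxy-5α-dauc-8-en-6α-yl 4-methoxybenzoate (CNP0211568.1)
Conditions: HF·pyridine, pyridine/THF, 0 °C to rt
Reagents that add atoms: none
Why: Fluoride-driven cleavage of both silyl ethers (strong Si–F bond) in pyridine-buffered HF should free the tertiary C4 and the allylic C10 hydroxyl groups without ionising the allylic alcohol or cleaving the aryl ester.

**Compound list**

1 | (S)-terpinen-4-ol | CC1=CC[C@](O)(C(C)C)CC1 | starting material
2 | (S)-triethyl{[4-methyl-1-(propan-2-yl)cyclohex-3-en-1-yl]oxy}silane | CC1=CC[C@](O[Si](CC)(CC)CC)(C(C)C)CC1 | intermediate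
3 | methoxy hydroperoxide: (3S)-6-hydroperoxy-6-methoxy-3-(propan-2-yl)-3-(triethylsilyloxy)heptanal (C6 unassigned) | O=CC[C@](O[Si](CC)(CC)CC)(C(C)C)CCC(C)(OC)OO | intermediate
4 | hydroperoxy acetal: (5S)-2-hydroperoxy-2,7,7-trimethoxy-5-(propan-2-yl)-5-(triethylsilyloxy)heptane (C2 unassigned) | COC(OC)C[C@](O[Si](CC)(CC)CC)(C(C)C)CCC(C)(OC)OO | intermediate
5 | (5S)-7,7-dimethoxy-5-(propan-2-yl)-5-(triethylsilyloxy)heptan-2-one | COC(OC)C[C@](O[Si](CC)(CC)CC)(C(C)C)CCC(C)=O | intermediate
6 | diethyl {2-[methoxy(methyl)amino]-2-oxoethyl}phosphonate | CCOP(=O)(CC(=O)N(C)OC)OCC | starting material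
7 | (2E,6S)-N-methoxy-8,8-dimethoxy-N,3-dimethyl-6-(propan-2-yl)-6-(triethylsilyloxy)oct-2-enamide | COC(OC)C[C@](O[Si](CC)(CC)CC)(C(C)C)CC/C(C)=C/C(=O)N(C)OC | intermediate
8 | collidinium salt: 2,4,6-trimethylpyridinium N,O-acetal of 7 at C8, triflate (C8 unassigned) | COC(C[C@](O[Si](CC)(CC)CC)(C(C)C)CC/C(C)=C/C(=O)N(C)OC)[n+]1c(C)cc(C)cc1C.[O-]S(=O)(=O)C(F)(F)F | intermediate
9 | (2E,6S)-N-methoxy-N,3-dimethyl-8-oxo-6-(propan-2-yl)-6-(triethylsilyloxy)oct-2-enamide | O=CC[C@](O[Si](CC)(CC)CC)(C(C)C)CC/C(C)=C/C(=O)N(C)OC | intermediate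
10 | alkenyl nonaflate: enol nonafluorobutanesulfonate of aldehyde 9 (enol geometry unassigned) | O=S(=O)(OC=C[C@](O[Si](CC)(CC)CC)(C(C)C)CC/C(C)=C/C(=O)N(C)OC)C(F)(F)C(F)(F)C(F)(F)C(F)(F)F | intermediate
11 | (2E,6R)-6-ethynyl-N-methoxy-N,3,7-trimethyl-6-(triethylsilyloxy)oct-2-enamide | C#C[C@](O[Si](CC)(CC)CC)(C(C)C)CC/C(C)=C/C(=O)N(C)OC | intermediate
12 | ethylmagnesium bromide | CC[Mg]Br | starting material
13 | magnesium hemiaminal: bromomagnesium alkoxide of the ethyl adduct of 11, alkyne as bromomagnesium acetylide | Br[Mg]C#C[C@](O[Si](CC)(CC)CC)(C(C)C)CC/C(C)=C/C(CC)(O[Mg]Br)N(C)OC | intermediate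
14 | (4E,8R)-8-ethynyl-5,9-dimethyl-8-(triethylsilyloxy)dec-4-en-3-one | C#C[C@](O[Si](CC)(CC)CC)(C(C)C)CC/C(C)=C/C(=O)CC | intermediate
15 | tert-butyl{[(2Z,4E,8R)-8-ethynyl-5,9-dimethyl-8-(triethylsilyloxy)deca-2,4-dien-3-yl]oxy}dimethylsilane | C#C[C@](O[Si](CC)(CC)CC)(C(C)C)CC/C(C)=C/C(O[Si](C)(C)C(C)(C)C)=C/C | intermediate
16 | diiodomethane | ICI | starting material
17 | tert-butyl{[(1S,2R)-1-[(1E,5R)-5-ethynyl-2,6-dimethyl-5-(triethylsilyloxy)hept-1-en-1-yl]-2-methylcyclopropyl]oxy}dimethylsilane (cycloaddition precursor) | C#C[C@](O[Si](CC)(CC)CC)(C(C)C)CC/C(C)=C/[C@]1(O[Si](C)(C)C(C)(C)C)C[C@H]1C | intermediate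
18 | 9-(tert-butyldimethylsilyloxy)-4β-(triethylsilyloxy)dauca-5,9-diene, 1β-methyl, 8α-methyl (cycloadduct) | C[C@@H]1CC=C2[C@](O[Si](CC)(CC)CC)(C(C)C)CC[C@]2(C)C=C1O[Si](C)(C)C(C)(C)C | intermediate
19 | silyloxy epoxide: 9α,10α-epoxide of 18 with the silyloxy group on C9 | C[C@@H]1CC=C2[C@](O[Si](CC)(CC)CC)(C(C)C)CC[C@]2(C)[C@@H]3O[C@]13O[Si](C)(C)C(C)(C)C | intermediate
20 | 10α-(tert-butyldimethylsilyloxy)-4β-(triethylsilyloxy)dauc-5-en-9-one, 8α-methyl | C[C@@H]1CC=C2[C@](O[Si](CC)(CC)CC)(C(C)C)CC[C@]2(C)[C@H](O[Si](C)(C)C(C)(C)C)C1=O | intermediate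
21 | potassium enolate: potassium 8-en-9-olate of 20 | CC1=C([O-])[C@@H](O[Si](C)(C)C(C)(C)C)[C@@]2(C)CC[C@@](O[Si](CC)(CC)CC)(C(C)C)C2=CC1.[K+] | intermediate
22 | 10α-(tert-butyldimethylsilyloxy)-4β-(triethylsilyloxy)dauca-5,8-dien-9-yl trifluoromethanesulfonate | CC1=C(OS(=O)(=O)C(F)(F)F)[C@@H](O[Si](C)(C)C(C)(C)C)[C@@]2(C)CC[C@@](O[Si](CC)(CC)CC)(C(C)C)C2=CC1 | intermediate
23 | alkylborane: 6α-boryl-5α-H adduct of 22 | CC1=C(OS(=O)(=O)C(F)(F)F)[C@@H](O[Si](C)(C)C(C)(C)C)[C@@]2(C)CC[C@@](O[Si](CC)(CC)CC)(C(C)C)[C@@H]2[C@@H](B)C1 | intermediate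
24 | 10α-(tert-butyldimethylsilyloxy)-6α-hydroxy-4β-(triethylsilyloxy)-5α-dauc-8-en-9-yl trifluoromethanesulfonate | CC1=C(OS(=O)(=O)C(F)(F)F)[C@@H](O[Si](C)(C)C(C)(C)C)[C@@]2(C)CC[C@@](O[Si](CC)(CC)CC)(C(C)C)[C@@H]2[C@@H](O)C1 | intermediate
25 | 4-methoxybenzoyl chloride | COc1ccc(cc1)C(Cl)=O | starting material
26 | 10α-(tert-butyldimethylsilyloxy)-9-(trifluoromethanesulfonyloxy)-4β-(triethylsilyloxy)-5α-dauc-8-en-6α-yl 4-methoxybenzoate | CC1=C(OS(=O)(=O)C(F)(F)F)[C@@H](O[Si](C)(C)C(C)(C)C)[C@@]2(C)CC[C@@](O[Si](CC)(CC)CC)(C(C)C)[C@@H]2[C@@H](OC(=O)c3ccc(OC)cc3)C1 | intermediate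
27 | 10α-(tert-butyldimethylsilyloxy)-4β-(triethylsilyloxy)-5α-dauc-8-en-6α-yl 4-methoxybenzoate | CC1=C[C@@H](O[Si](C)(C)C(C)(C)C)[C@@]2(C)CC[C@@](O[Si](CC)(CC)CC)(C(C)C)[C@@H]2[C@@H](OC(=O)c3ccc(OC)cc3)C1 | intermediate
28 | 4β,10α-dihydroxy-5α-dauc-8-en-6α-yl 4-methoxybenzoate (CNP0211568.1) | COc1ccc(C(=O)O[C@H]2CC(C)=C[C@@H](O)[C@@]3(C)CC[C@@](O)(C(C)C)[C@H]23)cc1 | target

**Step count and risks**

Total step count: 15. Longest linear sequence: 15 steps (1 to 28).

Steps most likely to fail:

1. Step 9 (key step). The catalyst may not turn over because the methyl-bearing alkene carbon resists alkyne insertion, or the ring may open at C9–C8. The two bonds would then be made one after the other by known reactions, setting out from enone 14.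
   - Bu3SnH and AIBN in benzene at 80 °C should add a stannyl radical to the alkyne terminus and close the five-membered ring by 5-exo attack of the vinyl radical on C1 of the enone (tin-mediated radical enyne cyclisation). This gives the vinylstannane F1, with tin on the side of C1 as the less crowded isomer; facial control at C1 by C4 is the weak point of this sequence.
   - Iododestannylation (I2, CH2Cl2) gives the vinyl iodide F2, Stille coupling with Bu3SnCH2OH and Pd(PPh3)4 the allylic alcohol F3, and CBr4/PPh3 the allylic bromide F4.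
   - KN(SiMe3)2 in THF at high dilution should deprotonate the ethyl CH2 (C8) and close the seven-membered ring by intramolecular C-alkylation at C7, giving the bicyclic ketone F5 as C8 epimers.
   - Kinetic enolisation toward C10 (LiN(iPr)2, THF, −78 °C) and silylation with TBSOTf return to the route at 18. Its C8 epimer F6 is carried alongside through steps 10 and 11 because C8 becomes trigonal in 22.

2. Step 8. The dipeptide-bound carbenoid may discriminate poorly between the two faces of the dienol ether. The cyclopropane stereochemistry would then be sorted out after the cycloaddition. Setting out from 15, Et2Zn/CH2I2 without ligand gives 17 together with the mirror-image-cyclopropane diastereomer F7. The mixture is taken through step 9, where F7 is expected to give the C1,C8-diepimeric cycloadduct F8. 18 and F8 differ at a ring-fusion carbon next to C4 and should separate on silica gel, so the fallback returns to the route at 18 at the cost of half the material.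

3. Step 12. Borane may fail to add to an alkene placed between two quaternary carbons, or may add from the β face. Setting out from 22, mCPBA (NaHCO3, CH2Cl2), which tolerates hindered alkenes better, should give the 5α,6α-epoxide F9. Cp2TiCl (from Cp2TiCl2 and Mn) in wet THF should then open it by single-electron transfer from trivalent titanium to the tertiary C5 radical. Hydrogen-atom transfer to that radical from the less hindered α face leaves the oxygen on C6 (anti-Markovnikov reductive epoxide opening) and returns to the route at 24.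

**Further compounds**

F1 | step 9 | 1-[1-methyl-3-(propan-2-yl)-2-[(E)-(tributylstannyl)methylidene]-3-(triethylsilyloxy)cyclopentyl]butan-2-one (methyl cis to silyloxy) | CCC(=O)C[C@@]1(C)CC[C@@](O[Si](CC)(CC)CC)(C(C)C)/C1=C/[Sn](CCCC)(CCCC)CCCC
F2 | step 9 | 1-[2-[(E)-iodomethylidene]-1-methyl-3-(propan-2-yl)-3-(triethylsilyloxy)cyclopentyl]butan-2-one | CCC(=O)C[C@@]1(C)CC[C@@](O[Si](CC)(CC)CC)(C(C)C)/C1=C/I
F3 | step 9 | 1-[2-[(E)-2-hydroxyethylidene]-1-methyl-3-(propan-2-yl)-3-(triethylsilyloxy)cyclopentyl]butan-2-one | CCC(=O)C[C@@]1(C)CC[C@@](O[Si](CC)(CC)CC)(C(C)C)/C1=C/CO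
F4 | step 9 | 1-[2-[(E)-2-bromoethylidene]-1-methyl-3-(propan-2-yl)-3-(triethylsilyloxy)cyclopentyl]butan-2-one | CCC(=O)C[C@@]1(C)CC[C@@](O[Si](CC)(CC)CC)(C(C)C)/C1=C/CBr
F5 | step 9 | 4β-(triethylsilyloxy)dauc-5-en-9-one (C8 epimers) | CC1CC=C2[C@](O[Si](CC)(CC)CC)(C(C)C)CC[C@]2(C)CC1=O
F6 | step 9 | 9-(tert-butyldimethylsilyloxy)-4β-(triethylsilyloxy)dauca-5,9-diene, 8β-methyl (C8 epimer of 18) | C[C@H]1CC=C2[C@](O[Si](CC)(CC)CC)(C(C)C)CC[C@]2(C)C=C1O[Si](C)(C)C(C)(C)C
F7 | step 8 | tert-butyl{[(1R,2S)-1-[(1E,5R)-5-ethynyl-2,6-dimethyl-5-(triethylsilyloxy)hept-1-en-1-yl]-2-methylcyclopropyl]oxy}dimethylsilane | C#C[C@](O[Si](CC)(CC)CC)(C(C)C)CC/C(C)=C/[C@@]1(O[Si](C)(C)C(C)(C)C)C[C@@H]1C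
F8 | step 8 | 9-(tert-butyldimethylsilyloxy)-4β-(triethylsilyloxy)dauca-5,9-diene epimeric at C1 and C8 (1-methyl trans to the C4 silyloxy group) | C[C@H]1CC=C2[C@](O[Si](CC)(CC)CC)(C(C)C)CC[C@@]2(C)C=C1O[Si](C)(C)C(C)(C)C
F9 | step 12 | 10α-(tert-butyldimethylsilyloxy)-5α,6α-epoxy-4β-(triethylsilyloxy)dauc-8-en-9-yl trifluoromethanesulfonate | CC1=C(OS(=O)(=O)C(F)(F)F)[C@@H](O[Si](C)(C)C(C)(C)C)[C@@]2(C)CC[C@@](O[Si](CC)(CC)CC)(C(C)C)[C@@]23O[C@H]3C1
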